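**Retrosynthetic overview**

1. Ring numbering: C1 = quaternary carbinol carrying C7H2OBz, C2 = CHOH, C3 and C4 = CH2, C5 = CHOBz, C6 = CHOH. The strategy rests on the fact that the C2 and C6 hydroxyls lie on the same ring face as C7 while C3 is unsubstituted. The C2–O bond can therefore be made from the C7 oxygen side (as a carbonate) across C2=C3 of a 1,1-disubstituted cyclohexa-2,5-diene, and the iodine that lands on C3 is reduced off.
2. 17 ⇐ 16 (acetal cleavage) ⇐ oxirane 15 + benzoic acid (C5–O bond, anti opening) ⇐ alkene 14 (C2–OH-directed epoxidation on the C7 face) ⇐ diol 13 (C7 benzoylation).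
3. 13 ⇐ carbonate 12 ⇐ iodocarbonate 11 ⇐ dienylmethanol 7 + CO2 + NIS. This is the key disconnection: it forms the C2–O bond and the 1,3-dioxan-2-one ring, and sets C1, C2 and C3 by selecting one of two enantiotopic alkenes.
4. 7 ⇐ benzoic acid by Birch reduction, methyl ester formation, enolate hydroxylation at C1, MOM protection and LiAlH4 reduction. C7 is the former carboxyl carbon, and benzoic acid also supplies the C5 benzoate.
5. Ring order: the carbocycle is carried over from benzoic acid. The cyclic carbonate closes in step 6 and opens in step 8. The oxirane closes in step 10 and opens in step 11.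

Key step: step 6

Remark on the chemistry: the sense of induction of the bis(amidine) catalyst on this substrate cannot be predicted. Both antipodes are available from (R,R)- and (S,S)-1,2-diphenylethane-1,2-diamine, and the route is written for the antipode that gives 11.

**Route**

Step 1
Reactants: 1 benzoic acid
Product: 2 cyclohexa-2,5-diene-1-carboxylic acid
Conditions: Na (2.5 equiv), NH3(l)–EtOH, −78 °C; NH4Cl; then 2 M HCl to pH 2
Reagents that add atoms: none
Why: Birch reduction, in which electron transfer to the benzoate and protonation at C4 and then at the carboxylate-bearing C1 give the non-conjugated 2,5-diene without forming a stereocentre.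

Step 2
Reactants: 2 cyclohexa-2,5-diene-1-carboxylic acid
Product: 3 methyl cyclohexa-2,5-diene-1-carboxylate
Conditions: Me3SiCHN2 (1.2 equiv, hexanes), MeOH–toluene (1:4), 0 °C → rt
Reagents that add atoms: (trimethylsilyl)diazomethane, C[Si](C)(C)C=[N+]=[N-]
Why: O-methylation of the carboxylic acid by diazomethane generated in situ from Me3SiCHN2 and methanol runs under neutral conditions, so the skipped diene is not moved into conjugation by acid or base.

Step 3
Reactants: 3 methyl cyclohexa-2,5-diene-1-carboxylate
Product: 5 methyl 1-hydroxycyclohexa-2,5-diene-1-carboxylate, via potassium dienolate 4 (not isolated)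
Conditions: KN(SiMe3)2 (1.1 equiv), THF, −78 °C; then 2-(benzenesulfonyl)-3-phenyloxaziridine (1.3 equiv), −78 °C; aqueous NH4Cl
Reagents that add atoms: 2-(benzenesulfonyl)-3-phenyloxaziridine, O=S(=O)(c1ccccc1)N1OC1c1ccccc1
Why: Enolate hydroxylation with an N-sulfonyloxaziridine (Davis oxidation), in which KN(SiMe3)2 removes the doubly allylic α-proton and the cross-conjugated dienolate 4 takes oxygen at C1, the carbon at which Birch-type dienolates react with electrophiles, leaving both ring alkenes in place and creating no stereocentre.

Step 4
Reactants: 5 methyl 1-hydroxycyclohexa-2,5-diene-1-carboxylate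
Product: 6 methyl 1-(methoxymethoxy)cyclohexa-2,5-diene-1-carboxylate
Conditions: MeOCH2Cl (3 equiv), iPr2NEt (5 equiv), Bu4NI (0.1 equiv), CH2Cl2, 0 → 40 °C
Reagents that add atoms: chloromethyl methyl ether, COCCl
Why: Acetal-type O-alkylation of the hindered tertiary hydroxyl by the reactive α-chloro ether under amine base with iodide catalysis avoids the strong acid or strong base that could aromatise the dienol.

Step 5
Reactants: 6 methyl 1-(methoxymethoxy)cyclohexa-2,5-diene-1-carboxylate
Product: 7 [1-(methoxymethoxy)cyclohexa-2,5-dien-1-yl]methanol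
Conditions: LiAlH4 (1.2 equiv), THF, 0 °C; aqueous NaOH work-up
Reagents that add atoms: none
Why: Hydride reduction of the ester to the primary alcohol with LiAlH4, to which the acetal and the isolated alkenes are inert.

Step 6
Reactants: 7 [1-(methoxymethoxy)cyclohexa-2,5-dien-1-yl]methanol, 8 carbon dioxide, 9 N-iodosuccinimide
Product: 11 (4aS,8S,8aS)-8-iodo-4a-(methoxymethoxy)-4a,7,8,8a-tetrahydro-4H-1,3-benzodioxin-2-one, via hydrogen carbonate 10 (not isolated)
Conditions: CO2 (1 atm), NIS (1.3 equiv), N,N′-bis[4-(pyrrolidin-1-yl)quinolin-2-yl]-1,2-diphenylethane-1,2-diamine·HN(SO2CF3)2 (single antipode, 10 mol %), 4 Å molecular sieves, toluene, −20 °C, dark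
Reagents that add atoms: carbon dioxide (8), O=C=O; N-iodosuccinimide (9), O=C1CCC(=O)N1I
Why: Proposed new method: the primary hydroxyl of 7 adds reversibly to CO2 to give hydrogen carbonate 10, which the amidine–amidinium pocket of the chiral Brønsted acid–base catalyst deprotonates and holds while the same catalyst activates NIS, so that iodonium transfer to one ring alkene on the face opposite C7 is followed by anti attack of the carbonate oxygen at the nearer alkene carbon C2. The closest known reaction type is the bis(amidine)·HN(SO2CF3)2-catalysed enantioselective iodocarbonation of acyclic homoallylic alcohols with CO2, taken together with catalytic desymmetrising halolactonisations and haloetherifications of 1,1-disubstituted cyclohexa-2,5-dienes, and the new element is their combination on a ring cis-alkene of a dienylmethanol. The 1,3-dioxan-2-one ring closes in the 6-exo-trig mode, since attack at C3 (7-endo) would give a strained bridged carbonate. Of the new stereocentres, C2 is fixed by the one-carbon tether (a six-membered ring through C7 forms only on the C7 face, giving the cis-fused bicycle), C3 by anti addition across the iodonium ion (iodine trans to the C2 oxygen), and C1 becomes stereogenic through the catalyst's choice between the two enantiotopic alkenes. The step needs enantiotopic-group selection, which is the task of the catalyst acting on the bound carbonate, and mono-functionalisation, which follows because 11 has no free nucleophile left for its remaining alkene. The MOM cap on the tertiary oxygen ensures that only the primary hydroxyl captures CO2, and the quaternary C1 blocks dehydrogenation of the skipped diene to an arene by NIS.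

Step 7
Reactants: 11 (4aS,8S,8aS)-8-iodo-4a-(methoxymethoxy)-4a,7,8,8a-tetrahydro-4H-1,3-benzodioxin-2-one
Product: 12 (4aS,8aR)-4a-(methoxymethoxy)-4a,7,8,8a-tetrahydro-4H-1,3-benzodioxin-2-one
Conditions: Bu3SnH (1.5 equiv), AIBN (0.1 equiv), toluene, 80 °C
Reagents that add atoms: none
Why: Radical chain dehalogenation, in which Bu3Sn• abstracts iodine and the secondary C3 radical is reduced by Bu3SnH faster than it can rearrange, removes the C3 stereocentre and leaves C1, C2, the carbonate and the alkene untouched.

Step 8
Reactants: 12 (4aS,8aR)-4a-(methoxymethoxy)-4a,7,8,8a-tetrahydro-4H-1,3-benzodioxin-2-one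
Product: 13 (1R,2S)-2-(hydroxymethyl)-2-(methoxymethoxy)cyclohex-3-en-1-ol
Conditions: K2CO3 (0.5 equiv), MeOH, 0 °C → rt
Reagents that add atoms: none
Why: Base-catalysed transesterification of the cyclic carbonate with methanol frees the C7 and C2 hydroxyls without breaking a ring C–O bond, so both stereocentres are retained.

Step 9
Reactants: 13 (1R,2S)-2-(hydroxymethyl)-2-(methoxymethoxy)cyclohex-3-en-1-ol
Product: 14 [(1S,6R)-6-hydroxy-1-(methoxymethoxy)cyclohex-2-en-1-yl]methyl benzoate
Conditions: PhCOCl (1.1 equiv), 2,4,6-collidine (2 equiv), CH2Cl2, −40 → 0 °C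
Reagents that add atoms: benzoyl chloride, O=C(Cl)c1ccccc1
Why: Chemoselective acylation, in which the primary C7 hydroxyl reacts with benzoyl chloride and the hindered base collidine at low temperature well before the secondary C2 hydroxyl that is flanked by the quaternary carbon.

Step 10
Reactants: 14 [(1S,6R)-6-hydroxy-1-(methoxymethoxy)cyclohex-2-en-1-yl]methyl benzoate
Product: 15 [(1S,2S,3R,6S)-3-hydroxy-2-(methoxymethoxy)-7-oxabicyclo[4.1.0]heptan-2-yl]methyl benzoate
Conditions: VO(acac)2 (5 mol %), t-BuOOH (1.5 equiv, decane), toluene, rt → 40 °C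
Reagents that add atoms: tert-butyl hydroperoxide, CC(C)(C)OO
Why: Hydroxyl-directed epoxidation with VO(acac)2 and t-BuOOH, as known for cyclohex-3-en-1-ols, in which the pseudoaxial homoallylic C2 hydroxyl binds the vanadium peroxide and delivers oxygen to the face of C5=C6 that it occupies, the C7 face, setting C5 and C6 with the oxirane oxygen cis to C7 and to the C2 hydroxyl.

Step 11
Reactants: 15 [(1S,2S,3R,6S)-3-hydroxy-2-(methoxymethoxy)-7-oxabicyclo[4.1.0]heptan-2-yl]methyl benzoate, 1 benzoic acid
Product: 16 [(1S,2S,3R,6R)-3-(benzoyloxy)-2,6-dihydroxy-1-(methoxymethoxy)cyclohexyl]methyl benzoate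
Conditions: PhCO2H (4 equiv), PhCO2Cs (0.5 equiv), DMF, 80 °C
Reagents that add atoms: benzoic acid (1), OC(=O)c1ccccc1
Why: Epoxide opening by a carboxylate (SN2, Fürst–Plattner trans-diaxial), in which benzoate attacks C5 from the face opposite the oxirane because C6 is neopentyl and inductively deactivated by the oxygen on C1 and because the half-chair with CH2OBz pseudoequatorial leads to C5 attack, inverts C5 and gives the C5 benzoate trans to the C6 hydroxyl.

Step 12
Reactants: 16 [(1S,2S,3R,6R)-3-(benzoyloxy)-2,6-dihydroxy-1-(methoxymethoxy)cyclohexyl]methyl benzoate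
Product: 17 [(1S,2S,3R,6R)-3-(benzoyloxy)-1,2,6-trihydroxycyclohexyl]methyl benzoate
Conditions: 3 M HCl–THF (1:2), 40 °C
Reagents that add atoms: none
Why: Acid-catalysed hydrolysis of the formaldehyde acetal through the oxocarbenium ion frees the tertiary hydroxyl, while the benzoates resist dilute aqueous acid, base-promoted acyl migration is kept slow, and no stereocentre is touched.

**Compound list**

1 | benzoic acid | OC(=O)c1ccccc1 | starting material
2 | cyclohexa-2,5-diene-1-carboxylic acid | OC(=O)C1C=CCC=C1 | intermediate
3 | methyl cyclohexa-2,5-diene-1-carboxylate | COC(=O)C1C=CCC=C1 | intermediate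
4 | potassium (cyclohexa-2,5-dien-1-ylidene)(methoxy)methanolate (dienolate of 3, not isolated) | COC([O-])=C1C=CCC=C1.[K+] | intermediate
5 | methyl 1-hydroxycyclohexa-2,5-diene-1-carboxylate | COC(=O)C1(O)C=CCC=C1 | intermediate
6 | methyl 1-(methoxymethoxy)cyclohexa-2,5-diene-1-carboxylate | COCOC1(C(=O)OC)C=CCC=C1 | intermediate
7 | [1-(methoxymethoxy)cyclohexa-2,5-dien-1-yl]methanol | COCOC1(CO)C=CCC=C1 | intermediate
8 | carbon dioxide | O=C=O | starting material
9 | N-iodosuccinimide | O=C1CCC(=O)N1I | starting material
10 | [1-(methoxymethoxy)cyclohexa-2,5-dien-1-yl]methyl hydrogen carbonate (not isolated) | COCOC1(COC(=O)O)C=CCC=C1 | intermediate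
11 | (4aS,8S,8aS)-8-iodo-4a-(methoxymethoxy)-4a,7,8,8a-tetrahydro-4H-1,3-benzodioxin-2-one (cis-fused; C2–O cis to C7, iodine trans to it) | O=C1OC[C@]2(OCOC)[C@H](O1)[C@@H](I)CC=C2 | intermediate
12 | (4aS,8aR)-4a-(methoxymethoxy)-4a,7,8,8a-tetrahydro-4H-1,3-benzodioxin-2-one | O=C1OC[C@]2(OCOC)[C@H](O1)CCC=C2 | intermediate
13 | (1R,2S)-2-(hydroxymethyl)-2-(methoxymethoxy)cyclohex-3-en-1-ol | OC[C@]1(OCOC)[C@H](O)CCC=C1 | intermediate
14 | [(1S,6R)-6-hydroxy-1-(methoxymethoxy)cyclohex-2-en-1-yl]methyl benzoate | O=C(OC[C@]1(OCOC)[C@H](O)CCC=C1)c1ccccc1 | intermediate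
15 | [(1S,2S,3R,6S)-3-hydroxy-2-(methoxymethoxy)-7-oxabicyclo[4.1.0]heptan-2-yl]methyl benzoate (oxirane oxygen cis to C7) | O=C(OC[C@]1(OCOC)[C@H](O)CC[C@@H]2O[C@@H]21)c1ccccc1 | intermediate
16 | [(1S,2S,3R,6R)-3-(benzoyloxy)-2,6-dihydroxy-1-(methoxymethoxy)cyclohexyl]methyl benzoate | O=C(OC[C@]1(OCOC)[C@H](O)CC[C@@H](OC(=O)c2ccccc2)[C@@H]1O)c1ccccc1 | intermediate
17 | [(1S,2S,3R,6R)-3-(benzoyloxy)-1,2,6-trihydroxycyclohexyl]methyl benzoate | O=C(OC[C@]1(O)[C@H](O)CC[C@@H](OC(=O)c2ccccc2)[C@@H]1O)c1ccccc1 | target

**Step count and risk**

Total step count: 12. Longest linear sequence: 12 steps (1 → 17).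

Steps most likely to fail:

1. Step 6 (proposed new method). The catalyst may discriminate the two enantiotopic ring alkenes poorly. CO2 uptake by the neopentyl-type alcohol may also be too slow, so that the iodonium ion is instead captured by the acetal oxygen on the other face (cyclic formal formation with loss of the methyl group), by the free hydroxyl at C3 (bridged ether formation), or relieved by a 1,2-shift towards the oxygen-bearing C1. The fallback uses known chemistry, sets out from 7 and returns at 13. A vanadium-catalysed asymmetric epoxidation of the homoallylic alcohol (VO(OiPr)3, a C2-symmetric N,N′-dihydroxy-N,N′-bis(diarylacetyl)cyclohexane-1,2-diamine ligand, cumene hydroperoxide, toluene, rt) would epoxidise one enantiotopic alkene on the C7 face to give [(1R,2S,6R)-2-(methoxymethoxy)-7-oxabicyclo[4.1.0]hept-3-en-2-yl]methanol F1. LiEt3BH in THF (0 °C → rt) would then deliver hydride anti at the unhindered C3, away from the quaternary carbon, to give diol 13 directly. Steps 6–8 are bypassed and the route continues with step 9.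

2. Step 11. Benzoate may attack the neopentyl C6 instead of C5 because the acetal oxygen on C1 is syn-axial to the incoming nucleophile, or the benzoyl groups may migrate between neighbouring oxygens at the temperature needed. The fallback sets out from 14 and returns at 16 without an epoxide. Hydrogen-bond-directed syn-dihydroxylation (OsO4, TMEDA, CH2Cl2, −78 °C, then aqueous NaHSO3) on the face of the C2 hydroxyl, which is also the face anti to the allylic acetal oxygen, would give [(1S,2S,3S,6R)-2,3,6-trihydroxy-1-(methoxymethoxy)cyclohexyl]methyl benzoate F2. A Mitsunobu reaction (PPh3, DIAD, PhCO2H, THF, 0 °C → rt) would then invert the only secondary carbinol that is not flanked by the quaternary carbon, C5, to give 16. Here the regiochemistry is decided by SN2 accessibility and not by the direction of an epoxide opening.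

3. Step 10. Oxygen transfer may be slow and facial control eroded because only one secondary homoallylic hydroxyl binds vanadium next to a quaternary centre. The fallback sets out from 13 and returns at 15 by inverting the order of oxidation and acylation, so that two hydroxyls on the C7 face direct the epoxidation. Diol 13 would be epoxidised (VO(acac)2, t-BuOOH, toluene, rt) to (1S,2S,3R,6S)-2-(hydroxymethyl)-2-(methoxymethoxy)-7-oxabicyclo[4.1.0]heptan-3-ol F3. Its primary hydroxyl would then be benzoylated (PhCOCl, 2,4,6-collidine, CH2Cl2, −40 → 0 °C) to give 15.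

**Further compounds**

F1 | step 6 | [(1R,2S,6R)-2-(methoxymethoxy)-7-oxabicyclo[4.1.0]hept-3-en-2-yl]methanol | OC[C@]1(OCOC)[C@@H]2O[C@@H]2CC=C1
F2 | step 11 | [(1S,2S,3S,6R)-2,3,6-trihydroxy-1-(methoxymethoxy)cyclohexyl]methyl benzoate | O=C(OC[C@]1(OCOC)[C@H](O)CC[C@H](O)[C@@H]1O)c1ccccc1
F3 | step 10 | (1S,2S,3R,6S)-2-(hydroxymethyl)-2-(methoxymethoxy)-7-oxabicyclo[4.1.0]heptan-3-ol | OC[C@]1(OCOC)[C@H](O)CC[C@@H]2O[C@@H]21
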